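The key step exploits the fact that O1, C5, C4 and C3 of the γ-lactone are a masked but-2-yn-1-ol. The ring is dissected at three bonds: C2–C3, O1–C2 and the bond from C4 to the benzylic carbon of ring B (3,4-dimethoxyphenyl). The alkynol already carries the ring A benzyl group (benzyl-protected 3-hydroxy-4,5-dimethoxyphenyl) on the carbon that becomes C3. Its magnesium alkoxide steers a CuI-catalysed anti addition of the ring B benzyl Grignard reagent, carbon to C4 and magnesium to C3; carbon dioxide then becomes C2 and acid closes the butenolide in the same flask. Asymmetric hydrogenation and epimerisation afterwards set C4 and C3 of the trans (3R,4R) lactone.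

Key step: step 6

Atom labels: lactone O1, C2 (carbonyl), C3 (bears the ring A benzyl group), C4 (bears the ring B benzyl group), C5 (CH2O). The target SMILES reads as the trans (3R,4R) lactone.

Assumption: Ru(OAc)2[(S)-BINAP] is taken to deliver hydrogen to the face of the butenolide that makes C4 R. Should a trial run show the opposite sense, the (R)-BINAP complex is used and nothing else changes.

Step 1
Reactants: 1 3-hydroxy-4,5-dimethoxybenzaldehyde
Product: 2 3-(benzyloxy)-4,5-dimethoxybenzaldehyde
Conditions: BnBr (1.1 equiv), K2CO3 (1.5 equiv), DMF, 60 °C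
Reagents that add atoms: benzyl bromide, BrCc1ccccc1
Why: Williamson ether synthesis, in which the potassium phenoxide should displace bromide cleanly while the aldehyde stays untouched; the benzyl ether is chosen because it tolerates Grignard reagents and leaves at the end by neutral hydrogenolysis.

Step 2
Reactants: 2 3-(benzyloxy)-4,5-dimethoxybenzaldehyde
Product: 3 [3-(benzyloxy)-4,5-dimethoxyphenyl]methanol
Conditions: NaBH4, MeOH, 0 °C to rt
Reagents that add atoms: none
Why: Hydride reduction of the aromatic aldehyde with NaBH4 should give the benzylic alcohol without affecting the three aryl ethers.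

Step 3
Reactants: 3 [3-(benzyloxy)-4,5-dimethoxyphenyl]methanol
Product: 4 1-(benzyloxy)-5-(bromomethyl)-2,3-dimethoxybenzene
Conditions: PBr3 (0.4 equiv), CH2Cl2, 0 °C
Reagents that add atoms: phosphorus tribromide, BrP(Br)Br
Why: Bromination of a benzylic alcohol with PBr3 (substitution through the phosphite ester) should be fast at 0 °C on this electron-rich ring, and the crude bromide is used promptly to avoid self-alkylation.

Step 4
Reactants: 5 propargyl alcohol (prop-2-yn-1-ol); 4 1-(benzyloxy)-5-(bromomethyl)-2,3-dimethoxybenzene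
Product: 7 4-[3-(benzyloxy)-4,5-dimethoxyphenyl]but-2-yn-1-ol, via dimagnesium salt of propargyl alcohol 6 (not isolated)
Conditions: 5 (2.0 equiv), EtMgBr (4.0 equiv), THF, 0 °C to rt; CuI (10 mol%), then 4 (1.0 equiv), 60 °C; aq NH4Cl
Reagents that add atoms: none
Why: Copper-catalysed sp–sp3 coupling of an alkynylmagnesium halide with a benzylic bromide, in which only the acetylide carbon of the C,O-dimagnesium salt 6 is nucleophilic enough to be benzylated, so the alcohol needs no protecting group and the precursor of the key step is reached directly.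

Step 5
Reactants: 8 3,4-dimethoxybenzyl chloride
Product: 9 (3,4-dimethoxybenzyl)magnesium chloride (titrated solution, used at once)
Conditions: Mg turnings (3 equiv, pre-activated), 2-MeTHF, 0–10 °C, slow addition of dilute 8
Reagents that add atoms: magnesium, [Mg]
Why: Grignard formation by insertion of magnesium into the benzylic C–Cl bond, with slow addition of dilute chloride to excess metal in 2-MeTHF at low temperature to hold Wurtz homocoupling of this electron-rich benzyl halide down.

Step 6
Reactants: 7 4-[3-(benzyloxy)-4,5-dimethoxyphenyl]but-2-yn-1-ol; 9 (3,4-dimethoxybenzyl)magnesium chloride; 10 carbon dioxide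
Product: 14 3-[3-(benzyloxy)-4,5-dimethoxybenzyl]-4-(3,4-dimethoxybenzyl)furan-2(5H)-one, via chloromagnesium alkoxide 11 (not isolated), via alkenylmagnesium chelate 12 (not isolated), via Z hydroxy acid 13 (not isolated)
Conditions: MeMgCl (1.0 equiv), 2-MeTHF, −20 °C; CuI (10 mol%), 9 (2.5 equiv), −20 °C to rt; CO2 (dry gas), −20 °C to rt; 2 M HCl, rt
Reagents that add atoms: none
Why: MeMgCl first converts 7 into the alkoxide 11, which binds the benzylcopper–magnesium species generated from 9 and CuI (monovalent copper) and directs the benzyl group to the proximal alkyne carbon (future C4) while magnesium ends on the distal carbon (future C3) on the opposite face, giving the five-membered oxamagnesacycle 12. The closest known reaction type is exactly this copper-catalysed anti-carbomagnesiation of propargylic alcohols with electrophilic trapping of the alkenylmagnesium, here by carboxylation, which forms C2–C3 with retention of alkene geometry and so places the carboxyl group cis to CH2OH. On acidification the Z hydroxy acid 13 should lactonise at once by attack of O1 on the carboxyl carbon, a 5-exo-trig acyl substitution that closes the butenolide ring. No stereocentre is created, and the selectivities that matter are regiochemistry and anti geometry, both secured by the alkoxide because only the anti adduct with magnesium on the distal carbon can be held in a five-membered chelate. Working at or below room temperature should keep the basic reagent from isomerising the doubly activated ArCH2–C≡C methylene to an allene, preforming the alkoxide saves one equivalent of 9, and surplus 9 is carboxylated to an arylacetic acid that a NaHCO3 wash removes from the neutral lactone.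

Step 7
Reactants: 14 3-[3-(benzyloxy)-4,5-dimethoxybenzyl]-4-(3,4-dimethoxybenzyl)furan-2(5H)-one
Product: 15 (3S,4R)-3-[3-(benzyloxy)-4,5-dimethoxybenzyl]-4-(3,4-dimethoxybenzyl)dihydrofuran-2(3H)-one (cis lactone)
Conditions: H2 (100 atm), Ru(OAc)2[(S)-BINAP] (2 mol%), MeOH/CH2Cl2, 50 °C
Reagents that add atoms: none
Why: Ruthenium–BINAP asymmetric hydrogenation of a butenolide, in which the chiral ruthenium hydride should add both hydrogens syn to one enantiotopic face of the C3=C4 bond, fixing C4 as R through catalyst control and, by syn addition, C3 as S (cis); the high pressure answers the tetrasubstituted alkene, and the benzyl ether and arenes are left alone.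

Step 8
Reactants: 15 (3S,4R)-3-[3-(benzyloxy)-4,5-dimethoxybenzyl]-4-(3,4-dimethoxybenzyl)dihydrofuran-2(3H)-one
Product: 16 (3R,4R)-3-[3-(benzyloxy)-4,5-dimethoxybenzyl]-4-(3,4-dimethoxybenzyl)dihydrofuran-2(3H)-one (trans lactone)
Conditions: DBU (1 equiv), toluene, 80 °C
Reagents that add atoms: none
Why: Base-mediated epimerisation through the lactone enolate, in which only C3 carries an acidic hydrogen, so equilibration with DBU should convert the cis isomer into the thermodynamically favoured trans (3R,4R) lactone and leave C4 unchanged.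

Step 9
Reactants: 16 (3R,4R)-3-[3-(benzyloxy)-4,5-dimethoxybenzyl]-4-(3,4-dimethoxybenzyl)dihydrofuran-2(3H)-one
Product: 17 (3R,4R)-4-(3,4-dimethoxybenzyl)-3-(3-hydroxy-4,5-dimethoxybenzyl)dihydrofuran-2(3H)-one
Conditions: H2 (1 atm), Pd/C (10 wt% Pd), EtOAc/EtOH, rt
Reagents that add atoms: none
Why: Palladium-catalysed hydrogenolysis of the benzyl aryl ether under neutral conditions should free the ring A phenol without touching the lactone or either stereocentre.

Compound list
1 | 3-hydroxy-4,5-dimethoxybenzaldehyde | COc1cc(C=O)cc(O)c1OC | starting material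
2 | 3-(benzyloxy)-4,5-dimethoxybenzaldehyde | COc1cc(C=O)cc(OCc2ccccc2)c1OC | intermediate
3 | [3-(benzyloxy)-4,5-dimethoxyphenyl]methanol | COc1cc(CO)cc(OCc2ccccc2)c1OC | intermediate
4 | 1-(benzyloxy)-5-(bromomethyl)-2,3-dimethoxybenzene | COc1cc(CBr)cc(OCc2ccccc2)c1OC | intermediate
5 | propargyl alcohol (prop-2-yn-1-ol) | C#CCO | starting material
6 | bromomagnesium 3-(bromomagnesio)prop-2-yn-1-olate (dimagnesium salt of propargyl alcohol) | Br[Mg]OCC#C[Mg]Br | intermediate
7 | 4-[3-(benzyloxy)-4,5-dimethoxyphenyl]but-2-yn-1-ol | COc1cc(CC#CCO)cc(OCc2ccccc2)c1OC | intermediate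
8 | 3,4-dimethoxybenzyl chloride | COc1ccc(CCl)cc1OC | starting material
9 | (3,4-dimethoxybenzyl)magnesium chloride | COc1ccc(C[Mg]Cl)cc1OC | intermediate
10 | carbon dioxide | O=C=O | starting material
11 | chloromagnesium 4-[3-(benzyloxy)-4,5-dimethoxyphenyl]but-2-yn-1-olate | COc1cc(CC#CCO[Mg]Cl)cc(OCc2ccccc2)c1OC | intermediate
12 | 3-[3-(benzyloxy)-4,5-dimethoxybenzyl]-4-(3,4-dimethoxybenzyl)-2,5-dihydro-1,2-oxamagnesole (five-membered O–Mg–C=C–CH2 chelate) | COc1ccc(CC2=C(Cc3cc(OCc4ccccc4)c(OC)c(OC)c3)[Mg]OC2)cc1OC | intermediate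
13 | (2Z)-2-[3-(benzyloxy)-4,5-dimethoxybenzyl]-3-(3,4-dimethoxybenzyl)-4-hydroxybut-2-enoic acid | OC/C(Cc1ccc(OC)c(OC)c1)=C(/Cc1cc(OCc2ccccc2)c(OC)c(OC)c1)C(=O)O | intermediate
14 | 3-[3-(benzyloxy)-4,5-dimethoxybenzyl]-4-(3,4-dimethoxybenzyl)furan-2(5H)-one | COc1ccc(CC2=C(Cc3cc(OCc4ccccc4)c(OC)c(OC)c3)C(=O)OC2)cc1OC | intermediate
15 | (3S,4R)-3-[3-(benzyloxy)-4,5-dimethoxybenzyl]-4-(3,4-dimethoxybenzyl)dihydrofuran-2(3H)-one (cis) | COc1ccc(C[C@H]2COC(=O)[C@H]2Cc2cc(OCc3ccccc3)c(OC)c(OC)c2)cc1OC | intermediate
16 | (3R,4R)-3-[3-(benzyloxy)-4,5-dimethoxybenzyl]-4-(3,4-dimethoxybenzyl)dihydrofuran-2(3H)-one (trans) | COc1ccc(C[C@H]2COC(=O)[C@@H]2Cc2cc(OCc3ccccc3)c(OC)c(OC)c2)cc1OC | intermediate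
17 | (3R,4R)-4-(3,4-dimethoxybenzyl)-3-(3-hydroxy-4,5-dimethoxybenzyl)dihydrofuran-2(3H)-one | COc1ccc(C[C@H]2COC(=O)[C@@H]2Cc2cc(O)c(OC)c(OC)c2)cc1OC | target

Total step count: 9.
Longest linear sequence: 8 steps (steps 1, 2, 3, 4, 6, 7, 8 and 9, from 1 to 17); step 5 is a one-step side branch.

Steps most likely to fail

Step 6. The benzylmagnesium reagent may add too slowly to the internal alkyne, the basic medium may isomerise the propargylic methylene to an allene, or the alkenylmagnesium may be protonated before it meets CO2. The fallback builds the same butenolide by cross-coupling on a preformed lactone ring; it sets out from 2 and 8 and returns at 14. Aldehyde 2 is condensed and reduced in one pot with tetronic acid (O=C1CC(=O)CO1), Hantzsch ester and catalytic L-proline in CH2Cl2 at rt (reductive alkylation). This should give 3-[3-(benzyloxy)-4,5-dimethoxybenzyl]-4-hydroxyfuran-2(5H)-one F1. Tf2O and iPr2NEt in CH2Cl2 at −78 °C convert it into 4-[3-(benzyloxy)-4,5-dimethoxybenzyl]-5-oxo-2,5-dihydrofuran-3-yl trifluoromethanesulfonate F2. In parallel, 8 is treated with Zn dust and LiCl in THF to give (3,4-dimethoxybenzyl)zinc chloride F3. A Negishi coupling of the two with Pd(PPh3)4 (zerovalent palladium) in THF at rt should deliver 14.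

Step 7. Hydrogen uptake at the tetrasubstituted alkene may be sluggish and facial selectivity poor. The fallback gives up catalyst control for a resolution; it sets out from 14 and returns at 17. Hydrogenation with H2 (4 atm) over Pd/C in EtOAc/AcOH saturates the alkene by syn addition and removes the benzyl group. The product is racemic cis-4-(3,4-dimethoxybenzyl)-3-(3-hydroxy-4,5-dimethoxybenzyl)dihydrofuran-2(3H)-one F4. DBU in toluene at 80 °C epimerises C3 to racemic trans-4-(3,4-dimethoxybenzyl)-3-(3-hydroxy-4,5-dimethoxybenzyl)dihydrofuran-2(3H)-one F5. Aminolysis with (S)-1-phenylethylamine and 2-hydroxypyridine in toluene at 100 °C opens the lactone to two diastereomeric hydroxy amides, which are separated by chromatography or crystallisation. They are (2R,3R)-3-(3,4-dimethoxybenzyl)-4-hydroxy-2-(3-hydroxy-4,5-dimethoxybenzyl)-N-[(1S)-1-phenylethyl]butanamide F6 and (2S,3S)-3-(3,4-dimethoxybenzyl)-4-hydroxy-2-(3-hydroxy-4,5-dimethoxybenzyl)-N-[(1S)-1-phenylethyl]butanamide F7. Heating F6 with TsOH in toluene at 90 °C should relactonise it to 17 with loss of the amine.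

Step 4. The sparingly soluble dimagnesium salt may couple slowly, so that homocoupling or reduction of the benzylic bromide competes. The fallback uses a protected mono-acetylide; it sets out from 5 and 4 and returns at 7. Propargyl alcohol 5 is protected with 3,4-dihydro-2H-pyran and PPTS in CH2Cl2 as 2-(prop-2-yn-1-yloxy)tetrahydro-2H-pyran F8. EtMgBr in THF converts it into the soluble [3-(tetrahydro-2H-pyran-2-yloxy)prop-1-yn-1-yl]magnesium bromide F9. CuI-catalysed coupling with 4 in THF at 60 °C gives 2-({4-[3-(benzyloxy)-4,5-dimethoxyphenyl]but-2-yn-1-yl}oxy)tetrahydro-2H-pyran F10. TsOH in MeOH at rt then releases 7.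

Further compounds
F1 | step 6 | 3-[3-(benzyloxy)-4,5-dimethoxybenzyl]-4-hydroxyfuran-2(5H)-one | COc1cc(CC2=C(O)COC2=O)cc(OCc2ccccc2)c1OC
F2 | step 6 | 4-[3-(benzyloxy)-4,5-dimethoxybenzyl]-5-oxo-2,5-dihydrofuran-3-yl trifluoromethanesulfonate | COc1cc(CC2=C(OS(=O)(=O)C(F)(F)F)COC2=O)cc(OCc2ccccc2)c1OC
F3 | step 6 | (3,4-dimethoxybenzyl)zinc chloride | COc1ccc(C[Zn]Cl)cc1OC
F4 | step 7 | racemic cis-4-(3,4-dimethoxybenzyl)-3-(3-hydroxy-4,5-dimethoxybenzyl)dihydrofuran-2(3H)-one, (3S,4R) and (3R,4S) enantiomers | COc1ccc(C[C@H]2COC(=O)[C@H]2Cc2cc(O)c(OC)c(OC)c2)cc1OC.COc1ccc(C[C@@H]2COC(=O)[C@@H]2Cc2cc(O)c(OC)c(OC)c2)cc1OC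
F5 | step 7 | racemic trans-4-(3,4-dimethoxybenzyl)-3-(3-hydroxy-4,5-dimethoxybenzyl)dihydrofuran-2(3H)-one, (3R,4R) and (3S,4S) enantiomers | COc1ccc(C[C@H]2COC(=O)[C@@H]2Cc2cc(O)c(OC)c(OC)c2)cc1OC.COc1ccc(C[C@@H]2COC(=O)[C@H]2Cc2cc(O)c(OC)c(OC)c2)cc1OC
F6 | step 7 | (2R,3R)-3-(3,4-dimethoxybenzyl)-4-hydroxy-2-(3-hydroxy-4,5-dimethoxybenzyl)-N-[(1S)-1-phenylethyl]butanamide | COc1ccc(C[C@@H](CO)[C@@H](Cc2cc(O)c(OC)c(OC)c2)C(=O)N[C@@H](C)c2ccccc2)cc1OC
F7 | step 7 | (2S,3S)-3-(3,4-dimethoxybenzyl)-4-hydroxy-2-(3-hydroxy-4,5-dimethoxybenzyl)-N-[(1S)-1-phenylethyl]butanamide | COc1ccc(C[C@H](CO)[C@H](Cc2cc(O)c(OC)c(OC)c2)C(=O)N[C@@H](C)c2ccccc2)cc1OC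
F8 | step 4 | 2-(prop-2-yn-1-yloxy)tetrahydro-2H-pyran (racemic acetal) | C#CCOC1CCCCO1
F9 | step 4 | [3-(tetrahydro-2H-pyran-2-yloxy)prop-1-yn-1-yl]magnesium bromide | Br[Mg]C#CCOC1CCCCO1
F10 | step 4 | 2-({4-[3-(benzyloxy)-4,5-dimethoxyphenyl]but-2-yn-1-yl}oxy)tetrahydro-2H-pyran (racemic acetal) | COc1cc(CC#CCOC2CCCCO2)cc(OCc2ccccc2)c1OC
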